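Readings and results come from a simulation with constants of no real substance; noise was put on by code.

| flask | J | Q | remark | time |
|---|---|---|---|---|
| alpha | 0.050 M | 0.10 M | run made earlier |  |
| delta | 0.20 M | 0.10 M | run made earlier |  |
| flask | 0.10 M | 0.100 M |  | 10 h |

| run | time / h | E / % | J / % |
|---|---|---|---|
| alpha | 0.0833 | 17.9 | 38.6 |
| alpha | 0.167 | 19.7 | 21.3 |
| alpha | 0.333 | 16.8 | 11.4 |
| alpha | 0.833 | 7.3 | 5.4 |
| alpha | 1.50 | 3.2 | 2.2 |
| alpha | 4.00 | 0.2 | 0 |
| alpha | 8.00 | 0 | 0 |
| delta | 0.0833 | 19.7 | 45.0 |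
| delta | 0.167 | 26.8 | 28.9 |
| delta | 0.333 | 30.7 | 19.1 |
| delta | 0.833 | 26.9 | 16.8 |
| delta | 1.50 | 24.1 | 18.5 |
| delta | 4.00 | 23.6 | 18.5 |
| delta | 8.00 | 24.1 | 19.1 |

(each reading ± 0.3 percentage points)

- a reading or a percentage of E counts all its forms, free or not

- time, not beyond 10 h, at which the flask holds most E
- the amount of E, in percent of the J charged, at that time

I begin with an easy reading and then keep a ledger of J.

1. In alpha, J and E read 0% and 0% at 8.00 h, so a J molecule there ends outside what I can read.
2. In delta, at the same cQ, J and E together read 42.6% at 1.50 h and 43.2% at 8.00 h. I take it that the loss stops when Q stops.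
3. So a J molecule meets a fork: it stays in the readings as J or E, or it leaves them. Delta's readings lose 0.114 M of J against 0.10 M of Q charged. That gives 1.14 moles of J lost from the readings per mole of Q charged, the bill.
4. Bill times cQ, over cJ, is the cover. Delta's is 0.568, alpha's 2.27.
5. The flask's cover is 1.14, above one. So my ledger books J and E in the flask as falling to low readings.
6. The flask also has alpha's cQ, so I commit to a peak near alpha's 0.167 h, a little above 19.7%.

The forecast says 25% at 0.27 h, reasoning that “it falls between the two runs”. Mine is earlier and lower.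

The flask gives 21.0% of E at 0.167 h, earlier than the forecast's 0.27 h.

    L ⇌ E, rate k1*(cs1 - [E]) while solid is left; crystals form when [E] > cs1 (solubility = 34.0 mM, k = 15.0 min⁻¹)
    J + Q → G (k = 1.30 M⁻¹ min⁻¹)
    J ⇌ E (K = 0.910, k = 0.0800 min⁻¹)
    Z ⇌ J (k = 0.0450 min⁻¹)
    E ⇌ Z (K = 0.430, k = 0.110 min⁻¹)

Half of the turnover of the step from J + Q to G up to 10 h is done by 0.193 h. With its cover of 1.14, the flask holds G 97.0% at 10.0 h, with J 1.27%, E 1.18% and Z 0.508%, while Q stands at 2.95% of its own charge. A second flask, the same but with 0.25 M of J, has a cover of 0.454, so the ledger leaves 54.6% as J and E. At 10.0 h that flask holds J 14.9% and E 39.2%, crystals L counted, together 54.1%.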